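The data were computed with made-up constants, noise included.

At 40 h dawn stops and at 60 h dusk stops; both are charged alike.

in all of them: gas phase 9.5 mM (held)

| flask | substrate | remark | time |
|---|---|---|---|
| north-east | 0.050 M | run made earlier |  |
| south-west | 0.20 M | run made earlier |  |
| dawn | 0.10 M |  | 40 h |
| dusk | 0.10 M |  | 60 h |

| run | time / h | target / % | substrate / % |
|---|---|---|---|
| north-east | 3.00 | 10 | 87 |
| north-east | 5.00 | 23 | 81 |
| north-east | 8.00 | 35 | 66 |
| north-east | 15.0 | 50 | 46 |
| north-east | 25.0 | 46 | 31 |
| north-east | 40.0 | 38 | 18 |
| south-west | 2.50 | 6 | 95 |
| south-west | 8.00 | 16 | 80 |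
| south-west | 15.0 | 32 | 65 |
| south-west | 20.0 | 42 | 55 |
| south-west | 30.0 | 53 | 39 |
| south-west | 40.0 | 61 | 29 |

(standard deviation of a reading: 2 percentage points)

- at the start none of the gas phase is in solution
- a reading or a percentage of target counts all its forms, free or not

- which of the two there is more of at the end, dawn (over-reacted product / target)
- which of the two there is more of at the end, dusk (over-reacted product / target)
- final target, as a percentage of the substrate charged, in dawn
- final target, as a percentage of the substrate charged, in dusk

1. The decay constant (a pseudo-first-order constant) is the natural logarithm of one over the fraction of substrate left, divided by the time. The last readings give 0.0429 h⁻¹ for north-east and 0.0309 h⁻¹ for south-west.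

2. The charge of dawn and dusk lies midway between those runs on a logarithmic scale. Their decay constant is therefore taken as the geometric mean, 0.0364 h⁻¹. The substrate left is then 23.3% in dawn and 11.2% in dusk.

3. Whatever is neither substrate nor target counts as over-reacted product. At 40.0 h that is 44.0% in north-east and 10.0% in south-west. Their geometric mean, 21.0%, leaves dawn 55.7% target.

4. That mean is the weak link, since its two ends lie far apart. Reforged: over the last interval, the north-east readings show over-reacted product growing at 0.0333 h⁻¹ of the target present, close to the decay constant. With equal constants in a chain, target is the constant times the time times the fraction left. That gives 33.9% in dawn and 24.6% in dusk.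

5. My committed dawn value is the midpoint of the two estimates, 44.8% target, beside 31.9% over-reacted product. Scaled by the chain ratio, dusk has 32.5% target beside 56.3% over-reacted product.

The forecast differs: 57% target in dawn, with more target, and 42% in dusk, with more over-reacted product. Its ground is that “over-reaction is held back while substrate remains”.

Dawn ends with 45.0% target and 31.3% over-reacted product. Dusk ends with 32.0% target and 52.1% over-reacted product.

    gas phase ⇌ dissolved gas, rate k1*(csat - [dissolved gas]) (kL = 2.20 × 10⁻⁴ s⁻¹)
    substrate + dissolved gas ⇌ target (K = 330 M⁻¹, k = 0.00320 M⁻¹ s⁻¹)
    dissolved gas + target → over-reacted product (k = 0.00100 M⁻¹ s⁻¹)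
    crystals ⇌ target, rate k4*(cs4 - [target]) while solid is left; crystals form when [target] > cs4 (solubility = 42.0 mM, k = 2.80 × 10⁻⁴ s⁻¹)

The substrate left gives a decay constant of 0.0359 h⁻¹ in dawn, against the reckoned 0.0364 h⁻¹. In dusk it gives 0.0307 h⁻¹, lower than reckoned, and dusk holds 16% substrate against the reckoned 11.2%. A neighbouring flask is dusk with 0.25 M of substrate. The two runs give a power of 0.235 for the fall of the constant with charge. From 0.0364 h⁻¹, that power gives the neighbouring flask a reckoned 0.0294 h⁻¹ and a reckoned 17.1% substrate left at 60 h. The neighbouring flask holds 15% substrate at that time.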